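**Plan**

1. Retrosynthetic cuts, in order: the two C3–CHO bonds (one per ring), the ring B carboxyl (as an allyl ester, earlier an acetonide lactone), the C1–C6 bond of ring B, the chain C–C bond between an O-aroylglycolyl unit and a dioxinone keto-ester, and last the glycolate O–CH2 bond to ring A.
2. Enabling feature: ring B is a 2,4-dioxygenated benzoic acid whose C6 carries CH2–O–acyl, so C1–C6 plus the carboxyl carbon correspond to a tetraketide chain that starts with an O-acylated glycolyl unit, with the C2 oxygen and the carboxyl masked together as a dioxinone.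
3. Forward: ring A comes ready-made from orsellinic acid (MOM protection, O-alkylation with benzyl bromoacetate, debenzylation). Its acid chloride C-acylates the allyl keto-ester of 2,2,6-trimethyl-4H-1,3-dioxin-4-one, and deallylation–decarboxylation gives the diketo-dioxinone.
4. Ring B, the only ring built, then arises by base-mediated aldol aromatisation. The acetonide lactone is exchanged for an allyl ester, the phenols are freed, both rings are formylated at C3 and the allyl ester is removed.
5. Stereochemistry: the target has no stereocentre; the carbinol centres of the transient aldol adduct vanish on aromatisation.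

Key step: step 8

Remark: ring positions are numbered as in a benzoic acid (C1 carries the carboxyl carbon, C2 and C4 the oxygens, C3 the formyl group, C6 the methyl group of ring A or the CH2O group of ring B).
Remark: the 1,3-dicarbonyl compounds 12, 14, 15 and 16 are drawn as keto tautomers although they should be largely enolised, so the methine carbon of 14 and 15 is not a defined stereocentre; 17 is a transient diastereomer mixture.

**Route**

Step 1
Reactants: 1 orsellinic acid (2,4-dihydroxy-6-methylbenzoic acid)
Product: 3 2,4-bis(methoxymethoxy)-6-methylbenzoic acid, via methoxymethyl ester 2 (not isolated)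
Conditions: NaH (3.3 equiv), MOMCl (3.3 equiv), THF–DMF, 0 °C → rt; then 2 M aq NaOH, MeOH, 60 °C; cold 1 M HCl to pH 4
Reagents that add atoms: chloromethyl methyl ether (MOMCl), COCCl
Why: Williamson-type O-alkylation of the trisodium salt caps all three acidic oxygens, and the acylal-like methoxymethyl ester is then saponified selectively because aryl MOM ethers are inert to hydroxide.

Step 2
Reactants: 3 2,4-bis(methoxymethoxy)-6-methylbenzoic acid; 4 benzyl bromoacetate
Product: 5 2-(benzyloxy)-2-oxoethyl 2,4-bis(methoxymethoxy)-6-methylbenzoate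
Conditions: K2CO3, DMF, rt
Reagents that add atoms: none
Why: Carboxylate SN2 alkylation of an alpha-bromo ester forms the hindered ring A ester at oxygen, away from the flanked carbonyl carbon, so the two ortho substituents do not slow it.

Step 3
Reactants: 5 2-(benzyloxy)-2-oxoethyl 2,4-bis(methoxymethoxy)-6-methylbenzoate
Product: 6 {[2,4-bis(methoxymethoxy)-6-methylbenzoyl]oxy}acetic acid
Conditions: H2 (1 atm), 10% Pd/C, EtOAc, rt
Reagents that add atoms: none
Why: Catalytic hydrogenolysis removes only the benzyl ester, since the aryl MOM ethers and the non-benzylic aroyloxyacetate linkage are inert, and it is used here because no benzylic ester of ring B exists yet.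

Step 4
Reactants: 7 2,2-dimethyl-1,3-dioxane-4,6-dione (Meldrum's acid); 8 allyl alcohol
Product: 9 allyl hydrogen malonate (3-(allyloxy)-3-oxopropanoic acid)
Conditions: toluene, 110 °C
Reagents that add atoms: none
Why: Thermal alcoholysis of the cyclic acylal (ring-opening acyl substitution with loss of acetone) is the standard entry to malonic half esters.

Step 5
Reactants: 9 allyl hydrogen malonate; 10 2,2,6-trimethyl-4H-1,3-dioxin-4-one
Product: 12 allyl 4-(2,2-dimethyl-4-oxo-4H-1,3-dioxin-6-yl)-3-oxobutanoate, via malonyl chloride 11 (not isolated)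
Conditions: 9, (COCl)2, cat. DMF, CH2Cl2, 0 °C → rt; separately 10 (2 equiv), LiN(SiMe3)2 (2 equiv), THF, −78 °C; then 11, −78 → −20 °C
Reagents that add atoms: none
Why: The lithium dienolate of the dioxinone is acylated at its gamma (exocyclic) carbon by the acid chloride in a vinylogous Claisen-type C-acylation, with excess dienolate compensating for the acidity of the keto-ester formed.

Step 6
Reactants: 6 {[2,4-bis(methoxymethoxy)-6-methylbenzoyl]oxy}acetic acid; 12 allyl 4-(2,2-dimethyl-4-oxo-4H-1,3-dioxin-6-yl)-3-oxobutanoate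
Product: 14 allyl 2-({[2,4-bis(methoxymethoxy)-6-methylbenzoyl]oxy}acetyl)-4-(2,2-dimethyl-4-oxo-4H-1,3-dioxin-6-yl)-3-oxobutanoate, via acid chloride 13 (not isolated)
Conditions: 6, 1-chloro-N,N,2-trimethylprop-1-en-1-amine, CH2Cl2, 0 °C → rt; separately 12, MgCl2 (2 equiv), pyridine (2.7 equiv), CH2Cl2, 0 °C; then 13, 0 °C → rt
Reagents that add atoms: none
Why: MgCl2 and pyridine form the chelated magnesium enolate of the beta-keto ester under soft-enolisation conditions, which is acylated on carbon (Claisen-type C-acylation) by an acid chloride made under neutral conditions, so the MOM ethers meet no free HCl.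

Step 7
Reactants: 14 allyl 2-({[2,4-bis(methoxymethoxy)-6-methylbenzoyl]oxy}acetyl)-4-(2,2-dimethyl-4-oxo-4H-1,3-dioxin-6-yl)-3-oxobutanoate
Product: 16 5-(2,2-dimethyl-4-oxo-4H-1,3-dioxin-6-yl)-2,4-dioxopentyl 2,4-bis(methoxymethoxy)-6-methylbenzoate, via keto acid 15 (not isolated)
Conditions: Pd(PPh3)4 (5 mol %), morpholine (2 equiv), THF, 0 °C; pH 3 buffer work-up
Reagents that add atoms: none
Why: Zerovalent palladium ionises the allyl ester (Tsuji–Trost deallylation), morpholine captures the allyl group and the beta-keto acid loses CO2 spontaneously, while the cold, short reaction and acidic quench should keep the diketo-dioxinone from cyclising before isolation.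

Step 8
Reactants: 16 5-(2,2-dimethyl-4-oxo-4H-1,3-dioxin-6-yl)-2,4-dioxopentyl 2,4-bis(methoxymethoxy)-6-methylbenzoate
Product: 18 (7-hydroxy-2,2-dimethyl-4-oxo-4H-1,3-benzodioxin-5-yl)methyl 2,4-bis(methoxymethoxy)-6-methylbenzoate, via aldol carbinol 17 (not isolated)
Conditions: Et3N, CH2Cl2, 0 °C → rt
Reagents that add atoms: none
Why: Et3N generates the vinylogous enolate of the dioxinone, whose carbon alpha to the lactone carbonyl adds to the terminal, acyloxy-activated ketone to give carbinol 17; loss of water and enolisation of the remaining ketone then give the phenol of 18. The closest known reaction type is the base-mediated biomimetic aldol cycloaromatisation of 6-(2,4-dioxoalkyl)dioxinones to resorcylate acetonides. Ring B closes in a 6-(enolexo)-exo-trig aldol that forms its C1–C6 bond. No stereocentre is retained, because the two carbinol-stage centres of 17 are erased on aromatisation. The step needs C1-to-C6 aldol folding in preference to Claisen, pyrone or O-to-C acyl-transfer pathways. The dioxinone secures this by locking the carboxyl terminus as a non-acylating enol ester acetal, and the ring A benzoate is shielded from the enolate and the amine by its two ortho substituents.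

Step 9
Reactants: 18 (7-hydroxy-2,2-dimethyl-4-oxo-4H-1,3-benzodioxin-5-yl)methyl 2,4-bis(methoxymethoxy)-6-methylbenzoate
Product: 19 [7-(methoxymethoxy)-2,2-dimethyl-4-oxo-4H-1,3-benzodioxin-5-yl]methyl 2,4-bis(methoxymethoxy)-6-methylbenzoate
Conditions: MOMCl, i-Pr2NEt, CH2Cl2, 0 °C → rt
Reagents that add atoms: chloromethyl methyl ether (MOMCl), COCCl
Why: O-alkylation of the acidic, unhindered phenol para to the lactone carbonyl removes the proton that would otherwise give a phenoxide and deactivate that carbonyl towards the alkoxide of the next step.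

Step 10
Reactants: 19 [7-(methoxymethoxy)-2,2-dimethyl-4-oxo-4H-1,3-benzodioxin-5-yl]methyl 2,4-bis(methoxymethoxy)-6-methylbenzoate; 8 allyl alcohol
Product: 20 allyl 6-({[2,4-bis(methoxymethoxy)-6-methylbenzoyl]oxy}methyl)-2-hydroxy-4-(methoxymethoxy)benzoate
Conditions: NaH (1.5 equiv), allyl alcohol (3 equiv), THF, 0 °C → rt; AcOH quench
Reagents that add atoms: none
Why: Sodium allyloxide opens the activated salicylate acetonide by acyl substitution (transesterification with loss of acetone and release of the C2 phenoxide), whereas the unactivated, doubly ortho-substituted ring A ester should be spared.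

Step 11
Reactants: 20 allyl 6-({[2,4-bis(methoxymethoxy)-6-methylbenzoyl]oxy}methyl)-2-hydroxy-4-(methoxymethoxy)benzoate
Product: 21 allyl 6-{[(2,4-dihydroxy-6-methylbenzoyl)oxy]methyl}-2,4-dihydroxybenzoate
Conditions: HCl (1.25 M in MeOH), CH2Cl2, rt → 35 °C
Reagents that add atoms: none
Why: Acid-catalysed acetal exchange with methanol removes the three MOM ethers and traps the methoxymethyl cation as dimethoxymethane, while both hindered esters resist Fischer transesterification at this temperature.

Step 12
Reactants: 21 allyl 6-{[(2,4-dihydroxy-6-methylbenzoyl)oxy]methyl}-2,4-dihydroxybenzoate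
Product: 22 allyl 3-formyl-6-{[(3-formyl-2,4-dihydroxy-6-methylbenzoyl)oxy]methyl}-2,4-dihydroxybenzoate
Conditions: Cl2CHOMe (2.5 equiv), TiCl4 (6 equiv), CH2Cl2, −15 → 0 °C; then 1 M HCl
Reagents that add atoms: dichloromethyl methyl ether, COC(Cl)Cl; water, O
Why: Rieche formylation of the titanium phenoxides should attack C3 in both rings, because the chelate between the C2 oxygen and the ester fixes the C1–C2 double bond and sends the ortho-directing C4 oxygen to C3, while C5 is flanked by the C6 substituent; this is the pattern by which orsellinate esters give haematommate esters.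

Step 13
Reactants: 22 allyl 3-formyl-6-{[(3-formyl-2,4-dihydroxy-6-methylbenzoyl)oxy]methyl}-2,4-dihydroxybenzoate
Product: 23 barbatolic acid (3-formyl-6-{[(3-formyl-2,4-dihydroxy-6-methylbenzoyl)oxy]methyl}-2,4-dihydroxybenzoic acid)
Conditions: Pd(PPh3)4 (5 mol %), PhNHMe (3 equiv), THF, rt; dilute HCl wash
Reagents that add atoms: none
Why: Tsuji–Trost deallylation with zerovalent palladium and a weakly basic aniline as allyl acceptor frees the acid near neutrality, avoiding hydrogenolysis (which would cut the benzylic ester) and hydroxide (which would invite phthalide formation).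

**Compound list**

1 | orsellinic acid (2,4-dihydroxy-6-methylbenzoic acid) | Cc1cc(O)cc(O)c1C(=O)O | starting material
2 | methoxymethyl 2,4-bis(methoxymethoxy)-6-methylbenzoate | Cc1cc(OCOC)cc(OCOC)c1C(=O)OCOC | intermediate (not isolated)
3 | 2,4-bis(methoxymethoxy)-6-methylbenzoic acid | Cc1cc(OCOC)cc(OCOC)c1C(=O)O | intermediate
4 | benzyl bromoacetate | O=C(CBr)OCc1ccccc1 | starting material
5 | 2-(benzyloxy)-2-oxoethyl 2,4-bis(methoxymethoxy)-6-methylbenzoate | Cc1cc(OCOC)cc(OCOC)c1C(=O)OCC(=O)OCc1ccccc1 | intermediate
6 | {[2,4-bis(methoxymethoxy)-6-methylbenzoyl]oxy}acetic acid | Cc1cc(OCOC)cc(OCOC)c1C(=O)OCC(=O)O | intermediate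
7 | 2,2-dimethyl-1,3-dioxane-4,6-dione (Meldrum's acid) | CC1(C)OC(=O)CC(=O)O1 | starting material
8 | allyl alcohol (prop-2-en-1-ol) | C=CCO | starting material
9 | allyl hydrogen malonate | C=CCOC(=O)CC(=O)O | intermediate
10 | 2,2,6-trimethyl-4H-1,3-dioxin-4-one | CC1=CC(=O)OC(C)(C)O1 | starting material
11 | allyl 3-chloro-3-oxopropanoate (allyl malonyl chloride) | C=CCOC(=O)CC(=O)Cl | intermediate (not isolated)
12 | allyl 4-(2,2-dimethyl-4-oxo-4H-1,3-dioxin-6-yl)-3-oxobutanoate | C=CCOC(=O)CC(=O)CC1=CC(=O)OC(C)(C)O1 | intermediate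
13 | {[2,4-bis(methoxymethoxy)-6-methylbenzoyl]oxy}acetyl chloride | Cc1cc(OCOC)cc(OCOC)c1C(=O)OCC(=O)Cl | intermediate (not isolated)
14 | allyl 2-({[2,4-bis(methoxymethoxy)-6-methylbenzoyl]oxy}acetyl)-4-(2,2-dimethyl-4-oxo-4H-1,3-dioxin-6-yl)-3-oxobutanoate | Cc1cc(OCOC)cc(OCOC)c1C(=O)OCC(=O)C(C(=O)OCC=C)C(=O)CC1=CC(=O)OC(C)(C)O1 | intermediate
15 | 2-({[2,4-bis(methoxymethoxy)-6-methylbenzoyl]oxy}acetyl)-4-(2,2-dimethyl-4-oxo-4H-1,3-dioxin-6-yl)-3-oxobutanoic acid | Cc1cc(OCOC)cc(OCOC)c1C(=O)OCC(=O)C(C(=O)O)C(=O)CC1=CC(=O)OC(C)(C)O1 | intermediate (not isolated)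
16 | 5-(2,2-dimethyl-4-oxo-4H-1,3-dioxin-6-yl)-2,4-dioxopentyl 2,4-bis(methoxymethoxy)-6-methylbenzoate | Cc1cc(OCOC)cc(OCOC)c1C(=O)OCC(=O)CC(=O)CC1=CC(=O)OC(C)(C)O1 | intermediate (key-step precursor)
17 | (5-hydroxy-2,2-dimethyl-4,7-dioxo-4a,5,6,7-tetrahydro-4H-1,3-benzodioxin-5-yl)methyl 2,4-bis(methoxymethoxy)-6-methylbenzoate, diastereomer mixture | Cc1cc(OCOC)cc(OCOC)c1C(=O)OCC1(O)CC(=O)C=C2OC(C)(C)OC(=O)C12 | intermediate (not isolated)
18 | (7-hydroxy-2,2-dimethyl-4-oxo-4H-1,3-benzodioxin-5-yl)methyl 2,4-bis(methoxymethoxy)-6-methylbenzoate | Cc1cc(OCOC)cc(OCOC)c1C(=O)OCc1cc(O)cc2OC(C)(C)OC(=O)c12 | intermediate (key-step product)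
19 | [7-(methoxymethoxy)-2,2-dimethyl-4-oxo-4H-1,3-benzodioxin-5-yl]methyl 2,4-bis(methoxymethoxy)-6-methylbenzoate | Cc1cc(OCOC)cc(OCOC)c1C(=O)OCc1cc(OCOC)cc2OC(C)(C)OC(=O)c12 | intermediate
20 | allyl 6-({[2,4-bis(methoxymethoxy)-6-methylbenzoyl]oxy}methyl)-2-hydroxy-4-(methoxymethoxy)benzoate | Cc1cc(OCOC)cc(OCOC)c1C(=O)OCc1cc(OCOC)cc(O)c1C(=O)OCC=C | intermediate
21 | allyl 6-{[(2,4-dihydroxy-6-methylbenzoyl)oxy]methyl}-2,4-dihydroxybenzoate | Cc1cc(O)cc(O)c1C(=O)OCc1cc(O)cc(O)c1C(=O)OCC=C | intermediate
22 | allyl 3-formyl-6-{[(3-formyl-2,4-dihydroxy-6-methylbenzoyl)oxy]methyl}-2,4-dihydroxybenzoate | Cc1cc(O)c(C=O)c(O)c1C(=O)OCc1cc(O)c(C=O)c(O)c1C(=O)OCC=C | intermediate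
23 | barbatolic acid | Cc1cc(O)c(C=O)c(O)c1C(=O)OCc1cc(O)c(C=O)c(O)c1C(=O)O | target

**Step count**

Total: 13 steps. Longest linear sequence: 11 steps (steps 1, 2, 3, 6, 7, 8, 9, 10, 11, 12, 13); steps 4 and 5 form the side branch to keto-ester 12.

**Steps most likely to fail**

Step 12. The twofold electrophilic substitution may lose positional control, with attack at C5 of either ring (para to the chelated hydroxyl) or stopping after one formylation, so that isomer mixtures build up across two rings at once. The fallback stages the two formylations and makes the ring B one unambiguous. It sets out from 20, whose ring B has a single free phenol (C2–OH) with only one open ortho position (C3). Magnesium phenoxide-directed ortho-formylation (MgCl2, Et3N, paraformaldehyde, MeCN, reflux; Casnati–Skattebøl conditions) should give the ring B aldehyde F1. Methanolic HCl then removes the three MOM ethers to give the ring B formylated tetraphenol F2. A single Rieche formylation (Cl2CHOMe, TiCl4) is then needed only on ring A, since ring B is deactivated by its aldehyde. The route is rejoined at 22.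

Step 10. Allyloxide may attack the ring A ester instead of the lactone; the benzylic alkoxide so released would collapse onto the neighbouring lactone carbonyl to give a phthalide with loss of ring A, or the opening may simply stall. The fallback avoids base altogether. It sets out from 19, which is irradiated at 300 nm in CH2Cl2 containing allyl alcohol. Photochemical retro-[4+2] extrusion of acetone should give the ortho-quinone ketene F3, which is captured by the alcohol under neutral conditions. The route is rejoined at 20.

Step 6. Acylation of the magnesium enolate may go to oxygen, the alpha-acyloxyacetyl chloride may form a ketene and self-condense under pyridine, or the MOM ethers may be lost to adventitious HCl. The fallback inverts the chain assembly into a terminal Claisen condensation. It sets out from 6, which is coupled with N,O-dimethylhydroxylamine hydrochloride (EDC·HCl, i-Pr2NEt, CH2Cl2) to give the N-methoxy-N-methylamide F4. In parallel, 10 is acetylated at its gamma carbon (LiN(SiMe3)2, THF, −78 °C, then acetyl chloride) to give the keto-dioxinone F5. The dianion of F5 (LiN(i-Pr)2, 2 equiv, THF, −78 °C) is then acylated at its terminal methyl carbon by F4. This delivers the diketo-dioxinone directly, bypassing 14 and step 7, and the route is rejoined at 16.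

**Further compounds**

F1 | step 12 | allyl 6-({[2,4-bis(methoxymethoxy)-6-methylbenzoyl]oxy}methyl)-3-formyl-2-hydroxy-4-(methoxymethoxy)benzoate | Cc1cc(OCOC)cc(OCOC)c1C(=O)OCc1cc(OCOC)c(C=O)c(O)c1C(=O)OCC=C
F2 | step 12 | allyl 6-{[(2,4-dihydroxy-6-methylbenzoyl)oxy]methyl}-3-formyl-2,4-dihydroxybenzoate | Cc1cc(O)cc(O)c1C(=O)OCc1cc(O)c(C=O)c(O)c1C(=O)OCC=C
F3 | step 10 | [3-(methoxymethoxy)-5-oxo-6-(oxomethylidene)cyclohexa-1,3-dien-1-yl]methyl 2,4-bis(methoxymethoxy)-6-methylbenzoate (ortho-quinone ketene) | O=C=C1C(=O)C=C(OCOC)C=C1COC(=O)c1c(C)cc(OCOC)cc1OCOC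
F4 | step 6 | 2-[methoxy(methyl)amino]-2-oxoethyl 2,4-bis(methoxymethoxy)-6-methylbenzoate | Cc1cc(OCOC)cc(OCOC)c1C(=O)OCC(=O)N(C)OC
F5 | step 6 | 2,2-dimethyl-6-(2-oxopropyl)-4H-1,3-dioxin-4-one | CC(=O)CC1=CC(=O)OC(C)(C)O1
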